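Two questions are enough for this row, and each gets a follow-up at its weak spot.

| flask | first end groups | second end groups | one-sided end groups | protic impurity | remark | time |
|---|---|---|---|---|---|---|
| Tuesday's | 0.10 M | 0.090 M (fed, over 30 h) | 0.0032 M | 0.10 M | run made earlier; the fed solution adds 1.0 times the starting volume |  |
| Monday's | 0.10 M | 0.090 M (fed, over 30 h) | 0.0065 M | 0.10 M | run made earlier; the fed solution adds 1.0 times the starting volume |  |
| zeta | 0.10 M | 0.0900 M (fed, over 30 h) | 0.00300 M | 0.100 M | the fed solution adds 1.0 times the starting volume | 30 h |
| delta | 0.10 M | 0.0900 M (fed, over 30 h) | 0.00400 M | 0.100 M | the fed solution adds 1.0 times the starting volume | 30 h |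
| epsilon | 0.10 M | 0.0900 M (fed, over 30 h) | 0.00600 M | 0.100 M | the fed solution adds 1.0 times the starting volume | 30 h |
| eta | 0.10 M | 0.0900 M (fed, over 30 h) | 0.0100 M | 0.100 M | the fed solution adds 1.0 times the starting volume | 30 h |
| alpha | 0.10 M | 0.0900 M (fed, over 30 h) | 0.0150 M | 0.100 M | the fed solution adds 1.0 times the starting volume | 30 h |

- Tuesday's (time / h: links / %, first end groups / %): 8.00: 3.3, 94.8; 15.0: 6.0, 90.1; 25.0: 13.9, 82.0; 30.0: 17.6, 78.7
- Monday's (time / h: links / %, first end groups / %): 4.00: 1.0, 94.9; 10.0: 3.8, 90.5; 20.0: 10.1, 84.1; 30.0: 17.1, 76.2

(each reading ± 0.5 percentage points)

- amount of links at the end, in percent of the first end groups charged for zeta, delta, epsilon, eta, alpha, in this order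
- the course of these numbers from the first flask to the last (falls all the way / rises all the way / falls, then rises / hardly changes / rises, then falls)

- charges are per starting volume, the dose included; the dosed solution carries all of it
- what may be going on: second end groups + protic impurity -> quenched reagent; first end groups + one-sided end groups -> capped ends; first end groups + second end groups -> links; links <-> isomer of the product
- "hardly changes" means that all values lie within two and a half points (for a concentration: within two and a half percent of the largest)

Question: at one moment, which runs ahead, capping or link formation? Answer: read the gap, first end groups lost minus links formed, since first end groups leave by these two routes. In Monday's run at 4.00 h the gap is 4.1 percentage points against links of 1.0%, so capping is faster than link formation at that stage.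

Follow-up: how does that comparison drift? From 20.0 h to 30.0 h, Monday's links gain 7 points while the gap gains 0.9 points, so the order has reversed. Monday's final gap reads 6.7 points, near the 6.50% that the charge of one-sided end groups can cap one for one.

Question: what does a larger charge of one-sided end groups then do to links? Answer: it takes first end groups away early, and those left meet the same feed. Divide the links at the end by one minus c(one-sided end groups)/c(first end groups). Tuesday's run gives 18.2% and Monday's 18.3%, which differ by less than the scatter of a reading. I carry their mean, 18.2%, as the link share: the part of the uncapped first end groups that stands as links at the end of the feed, which makes it a conversion to links, not a selectivity.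

Follow-up: is that safe for alpha? Less so, because alpha's 0.0150 M lies above Monday's 0.0065 M, which makes it an extrapolation. My reckoning gives 17.7% for zeta and 15.5% for alpha, a fall of 2.2 points, so I say it hardly changes, though not by a wide margin.

The forecast gives 17.6%, 17.4%, 17.2%, 16.7% and 16.1%, with the shape hardly changes. It ends higher than my alpha, and of capping it says: “It simply removes first end groups early.”

    second end groups + protic impurity → quenched reagent (k = 0.470 M⁻¹ h⁻¹)
    first end groups + one-sided end groups → capped ends (k = 2.70 M⁻¹ h⁻¹)
    first end groups + second end groups → links (k = 0.390 M⁻¹ h⁻¹)
    links ⇌ isomer of the product (K = 3.50, k = 0.00320 h⁻¹)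

The flasks give 17.4%, 17.3%, 17.0%, 16.4% and 15.7%, with the shape hardly changes, and the forecast stands within the tolerance. In zeta, 2.87% of capped ends already stand at 15.0 h, nearly all of the 2.98% at 30.0 h. The link share applied to those zeta capped ends gives 17.7%. Applied to eta, whose capped ends reach 9.92%, it gives 16.4%, and eta holds 16.4%.

The earlier runs and the new flask are simulated with constants of no real substance; noise was put on by code.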